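**Retrosynthetic overview**

1. The strategy rests on the five-membered ring made of the quaternary bridgehead, the two alkene carbons (C=C–Me), the CH bridgehead and the acetoxy bridge carbon: it is a benzene ring less one carbon, with the seven-membered ring fused at the quaternary bridgehead and the neighbouring alkene carbon.
2. Late stage: acetates, the exo-methylene of the seven-ring lactone and the bridge carbinol (NaBH4 on the 7-ketone) are set last; the ketone comes from oxidative decarboxylation of the 7-hydroxy-7-carboxylic acid 40.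
3. Key disconnection: 40 arises by benzilic acid contraction of the bicyclo[2.2.2]oct-5-ene-2,3-dione 38 (norbornene formed last).
4. 38 comes from a Diels–Alder reaction between the masked ortho-quinone of benzosuberane lactone phenol 16 and α-methylene lactone 35 (bicyclo[2.2.2]octene, spiro centre, both bridgeheads).
5. 16: Cu-catalysed conjugate addition, Evans aldol (lactone ring), then Friedel–Crafts (seven-membered ring). 35: organocatalytic Michael/aldol condensation (cyclohexene), then oxa-Michael (lactone ring).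

Key step: step 26

Remark: the primary alcohol is carried as a TBDPS ether (it must outlast trifluoroacetic acid in step 20), the ortho-quinone is masked as an acetoxy methoxy ketal so that unmasking needs no strong acid beside the tertiary allylic alcohol, and the configuration at the hydroxy acid carbon of 40 is immaterial because step 27 makes it a ketone; the Wittig reagent of step 3 and ester 24 are taken as commercial.

**Route**

Step 1
Reactants: 1 2-methoxy-5-methylphenol
Product: 2 1-methoxy-4-methyl-2-(propan-2-yloxy)benzene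
Conditions: 2-bromopropane, K2CO3, DMF, 60 °C
Reagents that add atoms: 2-bromopropane CC(C)Br
Why: Williamson ether synthesis on the phenoxide; the isopropyl ether is a weak ortho director and can later be cleaved with BCl3 beside the methyl ether.

Step 2
Reactants: 2 1-methoxy-4-methyl-2-(propan-2-yloxy)benzene
Product: 3 2-methoxy-5-methyl-3-(propan-2-yloxy)benzaldehyde
Conditions: n-BuLi, TMEDA, Et2O, 0 °C to rt; DMF, −78 °C to rt; 1 M HCl
Reagents that add atoms: N,N-dimethylformamide CN(C)C=O
Why: Directed ortho-metalation followed by Bouveault formylation; the methoxy group directs lithiation to its free ortho position, whereas the position between the isopropoxy and methyl groups is shielded on both sides.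

Step 3
Reactants: 3 2-methoxy-5-methyl-3-(propan-2-yloxy)benzaldehyde
Product: 4 S-ethyl (2E)-3-[2-methoxy-5-methyl-3-(propan-2-yloxy)phenyl]prop-2-enethioate
Conditions: S-ethyl 2-(triphenyl-λ5-phosphanylidene)ethanethioate, toluene, 80 °C
Reagents that add atoms: S-ethyl 2-(triphenyl-λ5-phosphanylidene)ethanethioate CCSC(=O)C=P(c1ccccc1)(c1ccccc1)c1ccccc1
Why: Wittig olefination with a stabilised ylide should give the E thioester, the substrate class suited to the next step.

Step 4
Reactants: 4 S-ethyl (2E)-3-[2-methoxy-5-methyl-3-(propan-2-yloxy)phenyl]prop-2-enethioate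
Product: 5 S-ethyl (3R)-3-[2-methoxy-5-methyl-3-(propan-2-yloxy)phenyl]butanethioate
Conditions: MeMgBr, CuBr·SMe2 (5 mol%), Josiphos ligand (6 mol%, antipode chosen for the 3R adduct), t-BuOMe, −75 °C
Reagents that add atoms: methylmagnesium bromide C[Mg]Br
Why: Copper-catalysed asymmetric conjugate addition of a Grignard reagent to an unsaturated thioester; the chiral diphosphine on copper selects the alkene face and so sets the benzylic methyl centre (R).

Step 5
Reactants: 5 S-ethyl (3R)-3-[2-methoxy-5-methyl-3-(propan-2-yloxy)phenyl]butanethioate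
Product: 6 (3R)-3-[2-methoxy-5-methyl-3-(propan-2-yloxy)phenyl]butanal
Conditions: i-Bu2AlH, CH2Cl2, −60 °C; Rochelle salt work-up
Reagents that add atoms: none
Why: Partial reduction of a thioester with i-Bu2AlH stops at the aldehyde because the thiohemiacetal aluminate is stable at low temperature; the benzylic centre is not enolisable.

Step 6
Reactants: 7 (4S)-4-benzyl-1,3-oxazolidin-2-one, 8 methyl 4-chloro-4-oxobutanoate
Product: 9 methyl 4-[(4S)-4-benzyl-2-oxo-1,3-oxazolidin-3-yl]-4-oxobutanoate
Conditions: n-BuLi, THF, −78 °C; then 8, −78 to 0 °C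
Reagents that add atoms: none
Why: N-acylation of the lithiated oxazolidinone by the acid chloride, the standard preparation of Evans imides.

Step 7
Reactants: 9 methyl 4-[(4S)-4-benzyl-2-oxo-1,3-oxazolidin-3-yl]-4-oxobutanoate, 6 (3R)-3-[2-methoxy-5-methyl-3-(propan-2-yloxy)phenyl]butanal
Product: 11 (4S)-4-benzyl-3-({(2R,3S)-2-[(2R)-2-[2-methoxy-5-methyl-3-(propan-2-yloxy)phenyl]propyl]-5-oxooxolan-3-yl}carbonyl)-1,3-oxazolidin-2-one, via aldol adduct 10 (not isolated)
Conditions: Bu2BOTf, i-Pr2NEt, CH2Cl2, −78 to 0 °C; pH 7 buffer, MeOH, H2O2; then TsOH (cat.), CH2Cl2, rt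
Reagents that add atoms: none
Why: Evans syn-aldol reaction through the Z boron enolate and a Zimmerman–Traxler transition state, in which the benzyl oxazolidinone sets both new centres (3S,4R in 10) over the remote benzylic centre, and the syn hydroxy ester then closes to the trans-disubstituted γ-lactone.

Step 8
Reactants: 11 lactone imide
Product: 12 (2R,3S)-2-[(2R)-2-[2-methoxy-5-methyl-3-(propan-2-yloxy)phenyl]propyl]-5-oxooxolane-3-carboxylic acid
Conditions: LiOH, H2O2, THF–H2O, 0 °C; Na2SO3; then HCl to pH 2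
Reagents that add atoms: hydrogen peroxide OO
Why: Hydroperoxide cleavage of the imide at the exocyclic carbonyl frees the acid and the auxiliary without epimerisation, and any lactone opened by hydroxide should reclose on acidification.

Step 9
Reactants: 12 paraconic acid
Product: 14 (6S,7R,9R)-configured trans-fused γ-lactone of 7-hydroxy-1-methoxy-4,9-dimethyl-5-oxo-2-(propan-2-yloxy)-6,7,8,9-tetrahydro-5H-benzo[7]annulen-6-ylacetic acid, via acid chloride 13 (not isolated)
Conditions: (COCl)2, DMF (cat.), CH2Cl2, 0 °C to rt; then SnCl4, CH2Cl2, −20 to 0 °C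
Reagents that add atoms: none
Why: Intramolecular Friedel–Crafts acylation closes the seven-membered ring at the only free position ortho to the tether, which is also para to the isopropoxy group.

Step 10
Reactants: 14 tricyclic keto lactone
Product: 15 (6S,7R,9R)-configured trans-fused γ-lactone of 7-hydroxy-1-methoxy-4,9-dimethyl-2-(propan-2-yloxy)-6,7,8,9-tetrahydro-5H-benzo[7]annulen-6-ylacetic acid
Conditions: H2 (4 atm), Pd/C (10%), AcOH, HClO4 (cat.), rt
Reagents that add atoms: none
Why: Acid-assisted hydrogenolysis of an electron-rich aryl ketone to the methylene group through the benzylic alcohol, without a free carbocation that could epimerise the neighbouring lactone carbon.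

Step 11
Reactants: 15 isopropyl ether
Product: 16 (6S,7R,9R)-configured trans-fused γ-lactone of 2,7-dihydroxy-1-methoxy-4,9-dimethyl-6,7,8,9-tetrahydro-5H-benzo[7]annulen-6-ylacetic acid
Conditions: BCl3, CH2Cl2, −78 to −20 °C; then H2O
Reagents that add atoms: none
Why: Selective Lewis acid dealkylation; BCl3 cleaves the secondary isopropyl aryl ether far faster than the methyl ether and leaves the lactone intact.

Step 12
Reactants: 17 (3R)-3,7-dimethyloct-6-enal ((R)-citronellal)
Product: 18 (4R)-4,8-dimethylnon-7-en-2-ol (both carbinol epimers)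
Conditions: MeMgBr, Et2O, 0 °C
Reagents that add atoms: methylmagnesium bromide C[Mg]Br
Why: Grignard addition to the aldehyde; the carbinol centre is left unselective because it becomes a ketone in step 15.

Step 13
Reactants: 18 (4R)-4,8-dimethylnon-7-en-2-ol
Product: 20 (4R)-4-methylheptane-1,6-diol, via hydroxy aldehyde 19 (not isolated)
Conditions: O3, CH2Cl2–MeOH, −78 °C; then NaBH4, −78 to 0 °C
Reagents that add atoms: ozone [O-][O+]=O
Why: Ozonolysis of the only alkene with reductive work-up turns the prenyl end into the primary alcohol and leaves the methyl-bearing centre untouched.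

Step 14
Reactants: 20 (4R)-4-methylheptane-1,6-diol
Product: 21 (4R)-7-{[tert-butyl(diphenyl)silyl]oxy}-4-methylheptan-2-ol
Conditions: t-BuPh2SiCl (1.05 equiv), imidazole, CH2Cl2, −20 to 0 °C
Reagents that add atoms: tert-butyl(chloro)diphenylsilane CC(C)(C)[Si](Cl)(c1ccccc1)c1ccccc1
Why: Silylation with the bulky chlorosilane is selective for the primary over the secondary alcohol.

Step 15
Reactants: 21 mono-silyl ether
Product: 22 (4R)-7-{[tert-butyl(diphenyl)silyl]oxy}-4-methylheptan-2-one
Conditions: Dess–Martin periodinane, CH2Cl2, rt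
Reagents that add atoms: none
Why: Dess–Martin oxidation of the secondary alcohol to the methyl ketone under neutral conditions.

Step 16
Reactants: 22 methyl ketone
Product: 23 (4R)-7-{[tert-butyl(diphenyl)silyl]oxy}-4-methyl-3-methylideneheptan-2-one
Conditions: paraformaldehyde, i-Pr2NH·CF3CO2H, THF, reflux
Reagents that add atoms: formaldehyde (as paraformaldehyde) C=O
Why: Mannich-type α-methylenation under ammonium salt catalysis reacts through the more substituted enol, so the methylene group enters at C-3 and the neighbouring stereocentre, which is not enolisable in the product, is kept.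

Step 17
Reactants: 23 enone, 24 tert-butyl 4-oxobutanoate
Product: 25 tert-butyl (3S)-5-[(2R)-5-{[tert-butyl(diphenyl)silyl]oxy}pentan-2-yl]-3-formyl-6-oxoheptanoate (both C-5 epimers)
Conditions: (S)-α,α-diphenylprolinol trimethylsilyl ether (20 mol%), ethyl 3,4-dihydroxybenzoate (20 mol%), neat, 4 °C to rt
Reagents that add atoms: none
Why: Enamine-catalysed asymmetric Michael addition of an aldehyde to a vinyl ketone; the E enamine of 24 is attacked on the face away from the diphenyl(silyloxy)methyl group, which sets the formyl-bearing centre (S), while the centre next to the ketone is left unselective because it becomes sp2 in step 21.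

Step 18
Reactants: 25 keto aldehyde
Product: 26 tert-butyl 2-[(1S)-5-[(2R)-5-{[tert-butyl(diphenyl)silyl]oxy}pentan-2-yl]-4-oxocyclohex-2-en-1-yl]acetate (both C-5 epimers)
Conditions: 0.1 M KOH (aq), n-Bu4NOH (cat.), Et2O–THF, rt
Reagents that add atoms: none
Why: Intramolecular aldol condensation (second stage of a Robinson annulation) of the methyl ketone onto the aldehyde is the only six-membered closure open, and the mild base should not enolise the γ-centre.

Step 19
Reactants: 26 cyclohexenone
Product: 27 tert-butyl 2-[(1R)-5-[(2R)-5-{[tert-butyl(diphenyl)silyl]oxy}pentan-2-yl]-4-oxo-5-(phenylselanyl)cyclohex-2-en-1-yl]acetate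
Conditions: LiN(i-Pr)2, THF, −78 °C; PhSeCl, −78 °C
Reagents that add atoms: benzeneselenenyl chloride Cl[Se]c1ccccc1
Why: Kinetic deprotonation of an enone gives the cross-conjugated α′-enolate, the only α-position available, and its selenenylation stores the future double bond at the side-chain-bearing carbon without forming a dienone that would aromatise.

Step 20
Reactants: 27 selenide
Product: 29 cis-fused (3aR,7aS; ring fusion as in 35) 5-[(2R)-5-{[tert-butyl(diphenyl)silyl]oxy}pentan-2-yl]-5-(phenylselanyl)hexahydro-1-benzofuran-2,6-dione, via enone acid 28 (not isolated)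
Conditions: CF3CO2H, CH2Cl2, 0 °C; evaporation; then NaHCO3 (aq), THF, rt
Reagents that add atoms: none
Why: Acidolysis of the tert-butyl ester followed by 5-exo-trig oxa-Michael addition of the carboxylate to the enone; the five-membered ring can only form cis-fused, so the new C–O centre is set by the adjacent organocatalytically formed centre.

Step 21
Reactants: 29 seleno keto lactone
Product: 31 cis-fused 5-[(2R)-5-{[tert-butyl(diphenyl)silyl]oxy}pentan-2-yl]-3,3a,7,7a-tetrahydro-1-benzofuran-2,6-dione, via selenoxide 30 (not isolated)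
Conditions: H2O2 (30%), pyridine, CH2Cl2, 0 °C to rt
Reagents that add atoms: none
Why: Selenoxide syn-elimination under near-neutral conditions should go toward the ring CH2 and give the endocyclic enone, avoiding base that could expel the β-acyloxy group.

Step 22
Reactants: 31 enone lactone
Product: 32 cis-fused 6-hydroxy-6-methyl-5-[(2R)-5-{[tert-butyl(diphenyl)silyl]oxy}pentan-2-yl]-3a,6,7,7a-tetrahydro-1-benzofuran-2(3H)-one (hydroxyl cis to the lactone oxygen)
Conditions: CeCl3 (anhydrous), MeMgBr, THF, −78 °C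
Reagents that add atoms: methylmagnesium bromide C[Mg]Br
Why: Organocerium 1,2-addition is fast and weakly basic, so the ketone reacts before the lactone and before enolisation; methyl should enter from the convex face anti to the lactone ring, placing the tertiary hydroxyl cis to the lactone oxygen.

Step 23
Reactants: 32 tertiary alcohol
Product: 35 (3aS,6R,7aS)-6-hydroxy-6-methyl-3-methylidene-5-[(2R)-5-{[tert-butyl(diphenyl)silyl]oxy}pentan-2-yl]-3a,6,7,7a-tetrahydro-1-benzofuran-2(3H)-one, via Mannich base 33 (not isolated), via methiodide 34 (not isolated)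
Conditions: LiN(i-Pr)2 (2.3 equiv), THF, −78 °C; CH2=NMe2 I, −78 to 0 °C; then MeI, MeOH, rt; then NaHCO3 (aq), EtOAc
Reagents that add atoms: N,N-dimethylmethyleneiminium iodide C=[N+](C)C.[I-]
Why: Eschenmoser methylenation of the lactone enolate (Mannich reaction, quaternisation, elimination) installs the exo-methylene group without touching the ring-fusion centres.

Step 24
Reactants: 16 benzosuberane lactone phenol, 35 α-methylene lactone
Product: 37 bicyclo[2.2.2]octenone adduct with acetoxy methoxy ketal (both ketal epimers), via acetoxy dienone 36 (not isolated)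
Conditions: PhI(OAc)2, NaHCO3, CH2Cl2, −20 to 0 °C; then 35, toluene, 70 °C
Reagents that add atoms: (diacetoxyiodo)benzene CC(=O)OI(OC(C)=O)c1ccccc1
Why: Wessely-type oxidative dearomatisation gives the non-dimerising masked ortho-quinone 36, which adds the methylene lactone in a Diels–Alder reaction in which the dienone carbonyl directs the lactone-bearing carbon to the neighbouring CH terminus and the methylene carbon to the fully substituted terminus (also the only sterically open pairing), the lactone carbonyl sits endo, the diene reacts anti to the pseudo-axial benzylic methyl group and the dienophile on its convex face syn to the ring-fusion hydrogen, which sets both bridgeheads and the spiro centre.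

Step 25
Reactants: 37 acetoxy methoxy ketal adduct
Product: 38 bicyclo[2.2.2]oct-5-ene-2,3-dione carrying both lactone halves
Conditions: K2CO3 (0.2 equiv), MeOH, −10 °C, dark; AcOH quench
Reagents that add atoms: none
Why: Methoxide-catalysed transesterification removes the acetyl group, and the resulting hemiketal collapses to the second carbonyl without acid, so the tertiary allylic alcohol and the silyl ether are not endangered.

Step 26
Reactants: 38 bicyclo[2.2.2]oct-5-ene-2,3-dione
Product: 40 7-hydroxynorbornene-7-carboxylic acid carrying both lactone halves, via tripotassium salt 39 (not isolated)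
Conditions: KOH (10 equiv), THF–H2O, 0 °C to rt, dark, Ar; then 1 M HCl to pH 2–3, rt
Reagents that add atoms: potassium hydroxide [K+].[OH-]
Why: Hydroxide adds to one of the two strained carbonyls of the dione bridge and the resulting alkoxide drives the adjacent bridgehead carbon (the CH bridgehead, or equally the quaternary one) onto the neighbouring carbonyl carbon in a 1,2-shift, turning the two-carbon dione bridge into a one-carbon C(OH)CO2− bridge. This is the benzilic acid rearrangement as known for bicyclic 1,2-diones whose bridgeheads cannot enolise, so no aldol or enolate path competes. The cyclopentene ring (quaternary bridgehead, C=C–Me, CH bridgehead, bridge carbon) is closed by this anionic 1,2-shift as a six-to-five ring contraction, not by cyclisation of an open chain, and the migrating carbon keeps its configuration, so both bridgeheads and the spiro centre are carried over unchanged. The only new stereocentre, the bridge carbon, is expected with hydroxyl anti to the alkene but is not relied on because step 27 makes it a ketone. The step needs the shift to win over hydroxide cleavage of the carbonyl–bridgehead bond and needs the lactones to survive: the strain of the 1,2-dione and irreversible carboxylate formation favour the shift, both migration modes give one constitution, and the two lactones opened by KOH (salt 39) should reclose at pH 2–3.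

Step 27
Reactants: 40 α-hydroxy acid
Product: 41 norbornen-7-one carrying both lactone halves
Conditions: Pb(OAc)4, pyridine, benzene, 0 °C to rt
Reagents that add atoms: none
Why: Oxidative decarboxylation of an α-hydroxy acid with Pb(OAc)4 gives the bridge ketone with loss of CO2, much faster than any reaction of the alkenes or the tertiary alcohol.

Step 28
Reactants: 41 bridge ketone
Product: 42 anti-7-norbornenol carrying both lactone halves
Conditions: NaBH4, MeOH–THF, −40 °C
Reagents that add atoms: none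
Why: Hydride reduction of a 7-norbornenone occurs from the alkene side, here reinforced by the exo cyclohexene ring on the saturated bridge, so the hydroxyl ends anti to the alkene as in the target, and the lactones are not reduced at this temperature.

Step 29
Reactants: 42 bridge alcohol
Product: 45 bis-lactone with exo-methylene on the seven-ring lactone, via Mannich base 43 (not isolated), via methiodide 44 (not isolated)
Conditions: LiN(i-Pr)2 (4 equiv), THF, −78 °C; CH2=NMe2 I, −78 to 0 °C; then MeI, MeOH, rt; then NaHCO3 (aq), EtOAc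
Reagents that add atoms: N,N-dimethylmethyleneiminium iodide C=[N+](C)C.[I-]
Why: Eschenmoser methylenation; only the trans-fused lactone has α-hydrogens (the spiro lactone is quaternary), and the two hydroxyl groups are merely deprotonated.

Step 30
Reactants: 45 silyl ether
Product: 46 triol (primary, bridge secondary and tertiary hydroxyl)
Conditions: HF·pyridine, pyridine, THF, 0 °C to rt
Reagents that add atoms: none
Why: Buffered fluoride desilylation frees the primary alcohol without base that could add alkoxide to the methylene lactone.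

Step 31
Reactants: 46 triol
Product: 47 CNP0257312.1 (target)
Conditions: Ac2O, pyridine, DMAP (5 mol%), CH2Cl2, 0 °C to rt
Reagents that add atoms: acetic anhydride CC(=O)OC(C)=O
Why: Acylation of the primary and the bridge secondary alcohols; the tertiary allylic alcohol should stay free under these mild conditions.

**Compound list**

1 | 2-methoxy-5-methylphenol | Cc1ccc(OC)c(O)c1 | starting material
2 | 1-methoxy-4-methyl-2-(propan-2-yloxy)benzene | Cc1ccc(OC)c(OC(C)C)c1 | intermediate
3 | 2-methoxy-5-methyl-3-(propan-2-yloxy)benzaldehyde | O=Cc1cc(C)cc(OC(C)C)c1OC | intermediate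
4 | S-ethyl (2E)-3-[2-methoxy-5-methyl-3-(propan-2-yloxy)phenyl]prop-2-enethioate | CCSC(=O)/C=C/c1cc(C)cc(OC(C)C)c1OC | intermediate
5 | S-ethyl (3R)-3-[2-methoxy-5-methyl-3-(propan-2-yloxy)phenyl]butanethioate | CCSC(=O)C[C@@H](C)c1cc(C)cc(OC(C)C)c1OC | intermediate
6 | (3R)-3-[2-methoxy-5-methyl-3-(propan-2-yloxy)phenyl]butanal | O=CC[C@@H](C)c1cc(C)cc(OC(C)C)c1OC | intermediate
7 | (4S)-4-benzyl-1,3-oxazolidin-2-one | O=C1N[C@@H](Cc2ccccc2)CO1 | starting material
8 | methyl 4-chloro-4-oxobutanoate | COC(=O)CCC(Cl)=O | starting material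
9 | methyl 4-[(4S)-4-benzyl-2-oxo-1,3-oxazolidin-3-yl]-4-oxobutanoate | COC(=O)CCC(=O)N1[C@@H](Cc2ccccc2)COC1=O | intermediate
10 | methyl (3S,4R,6R)-3-{[(4S)-4-benzyl-2-oxo-1,3-oxazolidin-3-yl]carbonyl}-4-hydroxy-6-[2-methoxy-5-methyl-3-(propan-2-yloxy)phenyl]heptanoate (syn-aldol adduct) | COC(=O)C[C@H](C(=O)N1[C@@H](Cc2ccccc2)COC1=O)[C@H](O)C[C@@H](C)c1cc(C)cc(OC(C)C)c1OC | intermediate
11 | (4S)-4-benzyl-3-({(2R,3S)-2-[(2R)-2-[2-methoxy-5-methyl-3-(propan-2-yloxy)phenyl]propyl]-5-oxooxolan-3-yl}carbonyl)-1,3-oxazolidin-2-one (trans lactone) | C1C(=O)O[C@H](C[C@@H](C)c2cc(C)cc(OC(C)C)c2OC)[C@H]1C(=O)N1[C@@H](Cc2ccccc2)COC1=O | intermediate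
12 | (2R,3S)-2-[(2R)-2-[2-methoxy-5-methyl-3-(propan-2-yloxy)phenyl]propyl]-5-oxooxolane-3-carboxylic acid | C1C(=O)O[C@H](C[C@@H](C)c2cc(C)cc(OC(C)C)c2OC)[C@H]1C(O)=O | intermediate
13 | acid chloride of 12 | C1C(=O)O[C@H](C[C@@H](C)c2cc(C)cc(OC(C)C)c2OC)[C@H]1C(Cl)=O | intermediate
14 | (6S,7R,9R) trans-fused γ-lactone of 7-hydroxy-1-methoxy-4,9-dimethyl-5-oxo-2-(propan-2-yloxy)-6,7,8,9-tetrahydro-5H-benzo[7]annulen-6-ylacetic acid | C1C(=O)O[C@@H]2C[C@@H](C)c3c(OC)c(OC(C)C)cc(C)c3C(=O)[C@@H]12 | intermediate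
15 | (6S,7R,9R) trans-fused γ-lactone of 7-hydroxy-1-methoxy-4,9-dimethyl-2-(propan-2-yloxy)-6,7,8,9-tetrahydro-5H-benzo[7]annulen-6-ylacetic acid | C1C(=O)O[C@@H]2C[C@@H](C)c3c(OC)c(OC(C)C)cc(C)c3C[C@@H]12 | intermediate
16 | (6S,7R,9R) trans-fused γ-lactone of 2,7-dihydroxy-1-methoxy-4,9-dimethyl-6,7,8,9-tetrahydro-5H-benzo[7]annulen-6-ylacetic acid (phenol) | C1C(=O)O[C@@H]2C[C@@H](C)c3c(OC)c(O)cc(C)c3C[C@@H]12 | intermediate
17 | (3R)-3,7-dimethyloct-6-enal ((R)-citronellal) | CC(C)=CCC[C@@H](C)CC=O | starting material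
18 | (4R)-4,8-dimethylnon-7-en-2-ol (both C-2 epimers) | CC(C)=CCC[C@@H](C)CC(C)O | intermediate
19 | (4R)-6-hydroxy-4-methylheptanal | O=CCC[C@@H](C)CC(C)O | intermediate
20 | (4R)-4-methylheptane-1,6-diol | OCCC[C@@H](C)CC(C)O | intermediate
21 | (4R)-7-{[tert-butyl(diphenyl)silyl]oxy}-4-methylheptan-2-ol | CC(O)C[C@H](C)CCCO[Si](c1ccccc1)(c1ccccc1)C(C)(C)C | intermediate
22 | (4R)-7-{[tert-butyl(diphenyl)silyl]oxy}-4-methylheptan-2-one | CC(=O)C[C@H](C)CCCO[Si](c1ccccc1)(c1ccccc1)C(C)(C)C | intermediate
23 | (4R)-7-{[tert-butyl(diphenyl)silyl]oxy}-4-methyl-3-methylideneheptan-2-one | CC(=O)C(=C)[C@H](C)CCCO[Si](c1ccccc1)(c1ccccc1)C(C)(C)C | intermediate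
24 | tert-butyl 4-oxobutanoate | CC(C)(C)OC(=O)CCC=O | starting material
25 | tert-butyl (3S)-5-[(2R)-5-{[tert-butyl(diphenyl)silyl]oxy}pentan-2-yl]-3-formyl-6-oxoheptanoate (both C-5 epimers) | CC(=O)C(C[C@H](C=O)CC(=O)OC(C)(C)C)[C@H](C)CCCO[Si](c1ccccc1)(c1ccccc1)C(C)(C)C | intermediate
26 | tert-butyl 2-[(1S)-5-[(2R)-5-{[tert-butyl(diphenyl)silyl]oxy}pentan-2-yl]-4-oxocyclohex-2-en-1-yl]acetate (both C-5 epimers) | O=C1C=C[C@H](CC(=O)OC(C)(C)C)CC1[C@H](C)CCCO[Si](c2ccccc2)(c2ccccc2)C(C)(C)C | intermediate
27 | tert-butyl 2-[(1R)-5-[(2R)-5-{[tert-butyl(diphenyl)silyl]oxy}pentan-2-yl]-4-oxo-5-(phenylselanyl)cyclohex-2-en-1-yl]acetate | O=C1C=C[C@H](CC(=O)OC(C)(C)C)CC1([Se]c2ccccc2)[C@H](C)CCCO[Si](c2ccccc2)(c2ccccc2)C(C)(C)C | intermediate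
28 | 2-[(1R)-5-[(2R)-5-{[tert-butyl(diphenyl)silyl]oxy}pentan-2-yl]-4-oxo-5-(phenylselanyl)cyclohex-2-en-1-yl]acetic acid | O=C1C=C[C@H](CC(O)=O)CC1([Se]c2ccccc2)[C@H](C)CCCO[Si](c2ccccc2)(c2ccccc2)C(C)(C)C | intermediate
29 | cis-fused 5-[(2R)-5-{[tert-butyl(diphenyl)silyl]oxy}pentan-2-yl]-5-(phenylselanyl)hexahydro-1-benzofuran-2,6-dione | C1C(=O)O[C@H]2CC(=O)C([Se]c3ccccc3)([C@H](C)CCCO[Si](c3ccccc3)(c3ccccc3)C(C)(C)C)C[C@H]21 | intermediate
30 | selenoxide of 29 | C1C(=O)O[C@H]2CC(=O)C([Se](=O)c3ccccc3)([C@H](C)CCCO[Si](c3ccccc3)(c3ccccc3)C(C)(C)C)C[C@H]21 | intermediate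
31 | cis-fused 5-[(2R)-5-{[tert-butyl(diphenyl)silyl]oxy}pentan-2-yl]-3,3a,7,7a-tetrahydro-1-benzofuran-2,6-dione | C1C(=O)O[C@H]2CC(=O)C([C@H](C)CCCO[Si](c3ccccc3)(c3ccccc3)C(C)(C)C)=C[C@H]21 | intermediate
32 | cis-fused 6-hydroxy-6-methyl-5-[(2R)-5-{[tert-butyl(diphenyl)silyl]oxy}pentan-2-yl]-3a,6,7,7a-tetrahydro-1-benzofuran-2(3H)-one (hydroxyl cis to lactone oxygen) | C1C(=O)O[C@H]2C[C@@](C)(O)C([C@H](C)CCCO[Si](c3ccccc3)(c3ccccc3)C(C)(C)C)=C[C@H]21 | intermediate
33 | 3-[(dimethylamino)methyl] derivative of 32 (Mannich base, either C-3 epimer) | CN(C)CC1C(=O)O[C@H]2C[C@@](C)(O)C([C@H](C)CCCO[Si](c3ccccc3)(c3ccccc3)C(C)(C)C)=C[C@H]21 | intermediate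
34 | trimethylammonium iodide of 33 | C[N+](C)(C)CC1C(=O)O[C@H]2C[C@@](C)(O)C([C@H](C)CCCO[Si](c3ccccc3)(c3ccccc3)C(C)(C)C)=C[C@H]21.[I-] | intermediate
35 | (3aS,6R,7aS)-6-hydroxy-6-methyl-3-methylidene-5-[(2R)-5-{[tert-butyl(diphenyl)silyl]oxy}pentan-2-yl]-3a,6,7,7a-tetrahydro-1-benzofuran-2(3H)-one | C=C1C(=O)O[C@H]2C[C@@](C)(O)C([C@H](C)CCCO[Si](c3ccccc3)(c3ccccc3)C(C)(C)C)=C[C@H]21 | intermediate
36 | 6-acetoxy-6-methoxycyclohexa-2,4-dienone fused to the seven-ring lactone (masked ortho-quinone of 16, both ketal epimers) | C1C(=O)O[C@@H]2C[C@@H](C)C3=C(C[C@@H]12)C(C)=CC(=O)C3(OC)OC(C)=O | intermediate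
37 | Diels–Alder adduct: bicyclo[2.2.2]oct-5-en-2-one with 3-acetoxy-3-methoxy ketal, spiro lactone and seven-ring lactone (both ketal epimers) | C1C(=O)O[C@@H]2C[C@@H](C)[C@]34C[C@]5(C(=O)O[C@H]6C[C@@](C)(O)C([C@H](C)CCCO[Si](c7ccccc7)(c7ccccc7)C(C)(C)C)=C[C@H]65)[C@H](C(C)=C3C[C@@H]12)C(=O)C4(OC)OC(C)=O | intermediate
38 | bicyclo[2.2.2]oct-5-ene-2,3-dione carrying both lactone halves | C1C(=O)O[C@@H]2C[C@@H](C)[C@]34C[C@]5(C(=O)O[C@H]6C[C@@](C)(O)C([C@H](C)CCCO[Si](c7ccccc7)(c7ccccc7)C(C)(C)C)=C[C@H]65)[C@H](C(C)=C3C[C@@H]12)C(=O)C4=O | intermediate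
39 | tripotassium salt of the ring-contracted hydroxy acid with both lactones opened | O[C@@H]1C[C@@H](C)[C@]23C[C@@](C([O-])=O)([C@@H]4C=C([C@H](C)CCCO[Si](c5ccccc5)(c5ccccc5)C(C)(C)C)[C@](C)(O)C[C@@H]4O)[C@H](C(C)=C2C[C@H]1CC([O-])=O)[C@]3(O)C([O-])=O.[K+].[K+].[K+] | intermediate
40 | 7-hydroxynorbornene-7-carboxylic acid carrying both lactone halves (hydroxyl anti to the alkene) | C1C(=O)O[C@@H]2C[C@@H](C)[C@]34C[C@]5(C(=O)O[C@H]6C[C@@](C)(O)C([C@H](C)CCCO[Si](c7ccccc7)(c7ccccc7)C(C)(C)C)=C[C@H]65)[C@H](C(C)=C3C[C@@H]12)[C@]4(O)C(=O)O | intermediate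
41 | norbornen-7-one carrying both lactone halves | C1C(=O)O[C@@H]2C[C@@H](C)[C@]34C[C@]5(C(=O)O[C@H]6C[C@@](C)(O)C([C@H](C)CCCO[Si](c7ccccc7)(c7ccccc7)C(C)(C)C)=C[C@H]65)[C@H](C(C)=C3C[C@@H]12)C4=O | intermediate
42 | anti-7-norbornenol carrying both lactone halves | C1C(=O)O[C@@H]2C[C@@H](C)[C@]34C[C@]5(C(=O)O[C@H]6C[C@@](C)(O)C([C@H](C)CCCO[Si](c7ccccc7)(c7ccccc7)C(C)(C)C)=C[C@H]65)[C@H](C(C)=C3C[C@@H]12)[C@H]4O | intermediate
43 | α-[(dimethylamino)methyl] seven-ring lactone derived from 42 (Mannich base) | CN(C)CC1C(=O)O[C@@H]2C[C@@H](C)[C@]34C[C@]5(C(=O)O[C@H]6C[C@@](C)(O)C([C@H](C)CCCO[Si](c7ccccc7)(c7ccccc7)C(C)(C)C)=C[C@H]65)[C@H](C(C)=C3C[C@@H]12)[C@H]4O | intermediate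
44 | trimethylammonium iodide of 43 | C[N+](C)(C)CC1C(=O)O[C@@H]2C[C@@H](C)[C@]34C[C@]5(C(=O)O[C@H]6C[C@@](C)(O)C([C@H](C)CCCO[Si](c7ccccc7)(c7ccccc7)C(C)(C)C)=C[C@H]65)[C@H](C(C)=C3C[C@@H]12)[C@H]4O.[I-] | intermediate
45 | α-methylene seven-ring lactone with free bridge alcohol and silyl ether | C=C1C(=O)O[C@@H]2C[C@@H](C)[C@]34C[C@]5(C(=O)O[C@H]6C[C@@](C)(O)C([C@H](C)CCCO[Si](c7ccccc7)(c7ccccc7)C(C)(C)C)=C[C@H]65)[C@H](C(C)=C3C[C@@H]12)[C@H]4O | intermediate
46 | triol (desilylated 45) | C=C1C(=O)O[C@@H]2C[C@@H](C)[C@]34C[C@]5(C(=O)O[C@H]6C[C@@](C)(O)C([C@H](C)CCCO)=C[C@H]65)[C@H](C(C)=C3C[C@@H]12)[C@H]4O | intermediate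
47 | CNP0257312.1 | C=C1C(=O)O[C@@H]2C[C@@H](C)[C@]34C[C@]5(C(=O)O[C@H]6C[C@@](C)(O)C([C@H](C)CCCOC(C)=O)=C[C@H]65)[C@H](C(C)=C3C[C@@H]12)[C@H]4OC(C)=O | target

**Step count**

Total: 31 steps. Longest linear sequence: 20 steps (steps 12 to 31, from (R)-citronellal).

**Steps most likely to fail**

Step 24 (oxidative dearomatisation and Diels–Alder reaction). The acetoxy dienone may shift its acetoxy group and rearomatise, or lose facial control, at the temperature the crowded diene terminus demands, so that cycloaddition stalls or gives mixtures. Fallback, setting out from 16 and 35 and returning to the route at 38: oxidation of 16 with PhI(OAc)2 in CH2Cl2 in the presence of 4-methoxybenzyl alcohol should give a true mixed ketal, the 6-methoxy-6-(4-methoxybenzyloxy) dienone F1, which as a ketal should tolerate 110–140 °C. Cycloaddition with 35 in mesitylene would give the mixed ketal adduct F2. Oxidative removal of the 4-methoxybenzyl group with DDQ in wet CH2Cl2 would release a hemiketal that loses methanol to give dione 38 without acid.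

Step 26 (benzilic acid contraction). Hydroxide may cleave the bond between the hydrated carbonyl and the allylic CH bridgehead, opening the bicycle to a cyclohexene carboxylic acid instead of inducing the 1,2-shift, or relactonisation after acidification may be incomplete. Fallback, setting out from 38 and returning at 42: condensation of 38 with p-toluenesulfonohydrazide would give the mono-tosylhydrazone F3 (either carbonyl serves). Et3N would convert it into the α-diazo ketone F4 (Bamford–Stevens diazo formation). Photolysis in aqueous THF (Wolff rearrangement) would contract the same dione bridge to the norbornene-7-carboxylic acid F5. Kochi oxidative decarboxylation (Pb(OAc)4, Cu(OAc)2, pyridine, benzene, 80 °C) passes through the alkene-stabilised 7-norbornenyl cation and should give the anti acetate F6, whose methanolysis (K2CO3, MeOH, 0 °C) gives alcohol 42.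

Step 17 (organocatalytic Michael addition). Conjugate addition to the α-branched vinyl ketone may be slow, allowing self-aldolisation of aldehyde 24 and erosion of the enamine-derived centre. Fallback, setting out from 23 and 7 and returning at 25: acylation of 7 with tert-butyl 4-chloro-4-oxobutanoate (n-BuLi, THF) would give the tert-butyl succinyl imide F7. Its chlorotitanium enolate (TiCl4, i-Pr2NEt, CH2Cl2, −78 °C) should add to 23 in an Evans auxiliary-controlled Michael reaction to give the imide adduct F8 with the same sense at the new centre. LiBH4 would remove the auxiliary and reduce the ketone to the diol F9, and oxidation of both alcohols with Dess–Martin periodinane would return keto aldehyde 25.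

Further compounds
F1 | step 24 | 6-methoxy-6-[(4-methoxyphenyl)methoxy]cyclohexa-2,4-dienone fused to the seven-ring lactone (mixed ketal of the masked ortho-quinone) | C1C(=O)O[C@@H]2C[C@@H](C)C3=C(C[C@@H]12)C(C)=CC(=O)C3(OC)OCc1ccc(OC)cc1
F2 | step 24 | Diels–Alder adduct with methoxy (4-methoxybenzyloxy) ketal | C1C(=O)O[C@@H]2C[C@@H](C)[C@]34C[C@]5(C(=O)O[C@H]6C[C@@](C)(O)C([C@H](C)CCCO[Si](c7ccccc7)(c7ccccc7)C(C)(C)C)=C[C@H]65)[C@H](C(C)=C3C[C@@H]12)C(=O)C4(OC)OCc7ccc(OC)cc7
F3 | step 26 | mono-tosylhydrazone of dione 38 | C1C(=O)O[C@@H]2C[C@@H](C)[C@]34C[C@]5(C(=O)O[C@H]6C[C@@](C)(O)C([C@H](C)CCCO[Si](c7ccccc7)(c7ccccc7)C(C)(C)C)=C[C@H]65)[C@H](C(C)=C3C[C@@H]12)C(=NNS(=O)(=O)c7ccc(C)cc7)C4=O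
F4 | step 26 | α-diazo ketone from 38 | C1C(=O)O[C@@H]2C[C@@H](C)[C@]34C[C@]5(C(=O)O[C@H]6C[C@@](C)(O)C([C@H](C)CCCO[Si](c7ccccc7)(c7ccccc7)C(C)(C)C)=C[C@H]65)[C@H](C(C)=C3C[C@@H]12)C(=[N+]=[N-])C4=O
F5 | step 26 | norbornene-7-carboxylic acid carrying both lactone halves (either C-7 epimer) | C1C(=O)O[C@@H]2C[C@@H](C)[C@]34C[C@]5(C(=O)O[C@H]6C[C@@](C)(O)C([C@H](C)CCCO[Si](c7ccccc7)(c7ccccc7)C(C)(C)C)=C[C@H]65)[C@H](C(C)=C3C[C@@H]12)C4C(O)=O
F6 | step 26 | anti-7-acetoxynorbornene carrying both lactone halves | C1C(=O)O[C@@H]2C[C@@H](C)[C@]34C[C@]5(C(=O)O[C@H]6C[C@@](C)(O)C([C@H](C)CCCO[Si](c7ccccc7)(c7ccccc7)C(C)(C)C)=C[C@H]65)[C@H](C(C)=C3C[C@@H]12)[C@H]4OC(C)=O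
F7 | step 17 | tert-butyl 4-[(4S)-4-benzyl-2-oxo-1,3-oxazolidin-3-yl]-4-oxobutanoate | CC(C)(C)OC(=O)CCC(=O)N1[C@@H](Cc2ccccc2)COC1=O
F8 | step 17 | Michael adduct imide: tert-butyl (3S)-3-{[(4S)-4-benzyl-2-oxo-1,3-oxazolidin-3-yl]carbonyl}-5-[(2R)-5-{[tert-butyl(diphenyl)silyl]oxy}pentan-2-yl]-6-oxoheptanoate | CC(=O)C(C[C@@H](CC(=O)OC(C)(C)C)C(=O)N1[C@@H](Cc2ccccc2)COC1=O)[C@H](C)CCCO[Si](c1ccccc1)(c1ccccc1)C(C)(C)C
F9 | step 17 | tert-butyl (3S)-5-[(2R)-5-{[tert-butyl(diphenyl)silyl]oxy}pentan-2-yl]-6-hydroxy-3-(hydroxymethyl)heptanoate | CC(O)C(C[C@@H](CC(=O)OC(C)(C)C)CO)[C@H](C)CCCO[Si](c1ccccc1)(c1ccccc1)C(C)(C)C
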